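The data stem from a simulated flask with made-up constants; noise was put on by code.

In a one-step world the starting complex follows a single clock, and one number describes a flask.

the same everywhere: gas 0.76 mM (held)
- Monday's: starting complex 5 mM; temperature 9 °C; run made earlier
- Thursday's: starting complex 20 mM; temperature 17 °C; run made earlier
- midnight: starting complex 10 mM; temperature 5 °C; time 6.0 d
- spring: starting complex 10 mM; temperature 20 °C; time 6.0 d

- Monday's (time / d: starting complex / %, complex with one exchanged / %, complex with two exchanged / %): 0.500: 85.0, 12.6, 2.0; 1.04: 71.0, 22.1, 7.9; 2.50: 42.6, 27.5, 29.9; 6.00: 13.5, 15.6, 70.1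
- Thursday's (time / d: starting complex / %, complex with one exchanged / %, complex with two exchanged / %): 0.250: 90.9, 8.0, 0.2; 0.625: 78.1, 16.6, 4.6; 1.25: 61.4, 23.4, 14.9; 3.00: 34.3, 21.0, 44.0

(each reading ± 0.3 percentage points)

- at the start none of incoming ligand is dissolved
- what may be going on: starting complex + incoming ligand <-> leaving ligand + complex with one exchanged; complex with one exchanged + incoming ligand <-> leaving ligand + complex with two exchanged; gas <-> incoming ligand

- which of these there is most of at the end, counted by the starting complex in it, midnight (complex with one exchanged / starting complex / complex with two exchanged)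
- which of these there is most of at the end, counted by the starting complex in it, spring (complex with one exchanged / starting complex / complex with two exchanged)
- the largest of these amounts at the end, in percent of the starting complex charged, midnight
- the largest of these amounts at the end, in percent of the starting complex charged, spring

Monday's run at its last reading gives 0.334 d⁻¹ for this clock, the pseudo-first-order constant, ln(charged/left) over the time. Its first reading gives 0.325 d⁻¹, so Monday's line is nearly straight. Thursday's run, warmer, reads 0.395 d⁻¹ at 0.625 d.

But the clock contains the dissolved incoming ligand, a pool that starts empty and fills towards 0.76 mM. Thursday's first step, reckoned on the full charge, draws about 7.91 mM d⁻¹ from it, more than Monday's 1.67 mM d⁻¹, so Thursday's pool should stand lower and its clock should understate the warming.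

Midnight lies half as far below Monday as Thursday lies above, with twice Monday's charge. Its clock is therefore reckoned to stay under 0.307 d⁻¹.

That draws midnight's curve. Starting complex should end above 15.9%. Complex with two exchanged starts flat, as Thursday's 0.2% at 0.250 d shows. Complex with one exchanged, highest in Monday's readings at 27.5% after 2.50 d, should crest no sooner than 2.72 d. Midnight's whole time equals under 5.51 d of Monday's, and Monday's last slope then gives an estimate of under 64.5% for complex with two exchanged. The same scaling puts spring's clock near 0.421 d⁻¹.

The forecast names complex with two exchanged at 62% (56% to 67%) for midnight and complex with two exchanged at 82% (74% to 89%) for spring, holding that “the first step depends only weakly on temperature”.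

The flask gives complex with two exchanged at 51.1% at midnight, and complex with two exchanged at 80.7% in spring.

    starting complex + incoming ligand ⇌ leaving ligand + complex with one exchanged (K = 130, k = 15.0 M⁻¹ h⁻¹, Ea = 53.0 kJ mol⁻¹, ΔH = −57.0 kJ mol⁻¹)
    complex with one exchanged + incoming ligand ⇌ leaving ligand + complex with two exchanged (K = 180, k = 24.0 M⁻¹ h⁻¹, Ea = 63.0 kJ mol⁻¹, ΔH = 1.00 kJ mol⁻¹)
    gas ⇌ incoming ligand, rate k3*(csat - [incoming ligand]) (kL = 1.20 h⁻¹)
    (constants at 5 °C)

Midnight's clock reads 0.232 d⁻¹, below the reckoned 0.307 d⁻¹. Spring's reads 0.415 d⁻¹, yet its forward first step alone, at the asked time, runs at 0.872 d⁻¹, twice that clock, and its starting complex goes from 8.29% to 6.59% by 60.0 d. For a neighbour of spring with 6.0 mM of starting complex, these two constants are taken as the ends of the range for the clock, so 0.534% to 8.29% should remain. That neighbour keeps 4.2%, a clock of 0.527 d⁻¹.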